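## The problem

Kanzonol X (26) is a (3R)-isoflavan: a chroman (rings A and C) carrying a resorcinol ring B at C3, with one 3-methylbut-2-enyl (prenyl) group on each arene. Its only stereocentre is C3, a benzylic methine between two methylene groups; nothing else in the molecule can relay to it, so it must be set by a reagent or an auxiliary. That centre should not stay next to a carbonyl group longer than necessary, because an α-aryl carbonyl centre epimerises easily. Both prenyl groups sit between two oxygen substituents (C8 between O1 and the C7 hydroxyl, C3' between the C2' and C4' hydroxyls), which are the positions that electrophilic substitution avoids in favour of C6 and C5'. The free phenols are electron-rich, ortho-prenylphenols cyclise to 2,2-dimethylchromans in strong acid, and the trisubstituted olefins tolerate neither hydrogenation nor electrophilic oxidants, so prenyl groups and free phenols must appear late. In a conventional approach ring A is a resorcinol on which the ether oxygen and the C4 carbon have to be placed regioselectively. The oxygen pattern of ring A removes that problem: C4a is para to the C7 hydroxyl, and O1 sits on C8a, ortho to C4a and meta to the C7 hydroxyl. Ring A is therefore a para-alkylphenol with one extra oxygen on a carbon that is a β carbon of the dienone in the corresponding para-quinol, so the C2 hydroxyl can be delivered there by conjugate addition and the arene restored by loss of water.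

## Retrosynthesis

**Prenyl C–C bonds and final deprotection (26 ⇐ 25 ⇐ 21 + 22).** The C8–CH2 and C3'–CH2 bonds are cut last in the analysis, so the prenyl groups go on last in the synthesis. Earlier introduction is excluded on three counts. The olefins would not survive the hydrogenolysis or the singlet-oxygen step. A substituent on ring A would make the two β carbons of the quinol non-equivalent. Both sites are exactly where directed ortho-metalation works best, each flanked by two coordinating oxygens. The precursor 21 is the tris(methoxymethyl) ether of the unsubstituted isoflavan triol, and two equivalents of prenyl bromide (22) supply the two side chains. The forward reaction must metalate twice in one molecule and alkylate at the primary carbon of the allylic bromide. The acetal ethers of 25 come off in dilute acid to give 26.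

**Protecting-group exchange (21 ⇐ 20 ⇐ 19).** No skeletal bond is cut. Ring B carries benzyl ethers through the first half because the ring-closing step ends in acid, which acetal ethers might not survive. It needs methoxymethyl ethers in the second half because they direct metalation and leave under conditions the prenyl groups tolerate. Hydrogenolysis of 19 to triol 20 and threefold acetalisation to 21 make the switch while the molecule still has no olefin.

**Ring C by the O1–C8a bond (19 ⇐ 17).** Cutting O1–C8a and, in the same thought, dearomatising ring A leads to the para-quinol 17, in which the primary C2 hydroxyl is five atoms from a dienone β carbon. The neighbouring cuts (O1–C2 by phenol alkylation, or C4–C4a by Friedel–Crafts chemistry) both require a resorcinol ring A and a choice between its two ortho positions. Here the two β carbons lead to the same product. Ring A thereby simplifies to a 4-hydroxybenzyl unit. The forward step must add the alkoxide to the dienone and then lose the tertiary hydroxyl as water without letting the quinol rearrange.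

**Dearomatisation (17 ⇐ 15 ⇐ 14).** The C4a–O bond of the quinol is traced to the para-alkylphenol 15 and an oxygen atom. Singlet oxygen is preferred to a trivalent iodine oxidant because it adds to the phenolate without passing through an ipso cation, so the free primary alcohol of 15 cannot close to a spiro ether and needs no protection. Phenol 15 comes from its silyl ether 14 with fluoride.

**The C3–C4 bond and the stereocentre (14 ⇐ 13 ⇐ 7 + 11).** Cutting C3–C4 divides the molecule into a ring B arylacetyl unit and a ring A benzyl electrophile of similar size, and turns the stereochemical problem into an auxiliary-controlled enolate alkylation, the best-understood way to make an α-aryl-β-aryl propanoyl unit. Cutting C3–C1' instead would need an asymmetric α-arylation with a hindered, doubly oxygenated aryl partner, and cutting C2–C3 would need a hydroxymethylation that places the bulky groups less favourably. The imide 7 and the benzylic bromide 11 are both simple. Reduction of 13 to alcohol 14 takes the stereocentre away from the carbonyl group at once.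

**Fragments (7 ⇐ 4 + 5; 4 ⇐ 1 + 2; 11 ⇐ 10 ⇐ 9 ⇐ 8).** Imide 7 is the N-acyl derivative of (R)-4-benzyloxazolidin-2-one (5) and acid 4. Acid 4 is traced to methyl (2,4-dihydroxyphenyl)acetate (1), whose two phenols are benzylated with two equivalents of benzyl bromide (2) to give ester 3, which is saponified in the same flask. The methyl ester is chosen over the free acid so that only the phenols consume benzyl bromide and the ortho-hydroxy acid, which lactonises easily to a benzofuranone, is never handled. Bromide 11 comes from 4-hydroxybenzaldehyde (8) by silylation (9), reduction (10) and bromination.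

## Roads not taken

**Alternative 1:** Ring C is cut at both C3–C4 and O1–C2. An isothiourea-bound ammonium enolate of the prenylated ring B arylacetic acid A3 would add through C3 to the methide carbon of the ring A ortho-quinone methide A2, generated in the flask, and the phenoxide would lactonise to the dihydrocoumarin A1. Reduction with LiAlH4 to the phenol–alcohol A4 and an intramolecular etherification would then give 25. Its merits are real: the fragments are joined and the stereocentre set in one catalytic step with no stoichiometric auxiliary, and both prenyl groups arrive on simple arenes, so no late twofold metalation is needed. In convergence this road is better than the chosen one. Its weak points for this target are as follows. A2 is a methide without a substituent on the exocyclic carbon, the most fleeting and dimerisation-prone kind. The C3 centre of A1 is benzylic and α to a lactone carbonyl, under the very base that generates A2. Ring C is closed as a lactone, opened by reduction and closed again as an ether. Each prenylated arene still needs its own directed metalation, so that problem is moved and not removed. Against the better convergence the chosen plan sets a stereocentre that is taken away from the carbonyl group immediately, and a ring closure that delivers the chroman oxidation level directly.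

**Alternative 2:** Ring B itself is cut (C2'–C3', C4'–C5', C1'–C2'). Irradiation of the chroman-3-yl diazo enone A6 would give a vinylketene by photochemical Wolff rearrangement. Addition to the prenyl-bearing siloxyalkyne A7, opening of the vinylcyclobutenone and 6π closure would give the bis(triisopropylsilyl) ether A5, with the C2' hydroxyl free. For ring B regiochemistry this is the best of all the options: the prenyl group is placed between the two oxygens by construction and the two ring B oxygens come out differentiated. The price is that A6 already contains rings A and C, the C3 stereocentre and the C8 prenyl group, so the harder half of the problem is left unsolved and a separate directed metalation on ring A is still needed. The C3 hydrogen of A6 is γ to the enone carbonyl and allylic, which puts the configuration at risk during diazo transfer. The ketene intermediates are also generated in the presence of two electron-rich trisubstituted olefins. The chosen plan is shorter, uses a commercial resorcinol unit for ring B, and accepts in exchange a late metalation on ring B.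

**Alternative 3:** Only the two aryl–CH2 bonds are cut: twofold ortho-lithiation of the tris(methoxymethyl) ether A9 (identical with 21), transmetalation to copper and alkylation with prenyl bromide (22) to A8 (identical with 25). This is not a rival to the endgame of the chosen plan but the same step. The difference lies in how A9 is reached: the road leaves that open to conventional isoflavan chemistry, for instance enantioselective hydrogenation of the isoflav-3-ene A10 with a catalyst of the type [Ir(cod)(L)]BArF (L = chiral phosphine–oxazoline). That could well be shorter than the ten-step longest linear sequence to 21 used here (twelve operations over both branches), and it avoids a stoichiometric auxiliary. Its weak points are that the whole stereochemical burden falls on the hydrogenation of a trisubstituted cyclic olefin bearing an ortho-substituted aryl group, and that building A10 requires acylation or alkylation of a resorcinol at one of two ortho positions. The chosen plan sets against the shorter sequence an auxiliary-controlled centre of predictable configuration and a ring A that never poses a resorcinol regiochemistry question.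

Key step: step 10

Assumption: the bicyclic intermediate 18 stands for both cis-fused ring-fusion diastereomers, which should form together (the two dienone β carbons are diastereotopic because of C3) and which give the same chromanol 19; its SMILES shows one of them.

## Route

Step 1
Reactants: 1 methyl (2,4-dihydroxyphenyl)acetate; 2 benzyl bromide
Product: 4 [2,4-bis(benzyloxy)phenyl]acetic acid, via methyl ester 3 (not isolated)
Conditions: BnBr (2.3 equiv), K2CO3, DMF, 60 °C; then NaOH (aq, excess), MeOH, 60 °C; HCl work-up
Reagents that add atoms: benzyl bromide (the second equivalent of 2; both benzyl groups stay in 4), BrCc1ccccc1; sodium hydroxide, [Na+].[OH-]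
Why: Williamson O-benzylation of the two phenols under carbonate, which is too weak a base to alkylate the ester α-carbon, then saponification of the methyl ester in the same pot; aryl benzyl ethers are inert to hydroxide.

Step 2
Reactants: 4 [2,4-bis(benzyloxy)phenyl]acetic acid; 5 (4R)-4-benzyl-1,3-oxazolidin-2-one
Product: 7 (4R)-4-benzyl-3-{[2,4-bis(benzyloxy)phenyl]acetyl}-1,3-oxazolidin-2-one, via mixed pivalic anhydride 6 (not isolated)
Conditions: PivCl, Et3N, THF, −20 °C; then 5, LiCl, −20 °C → rt
Reagents that add atoms: none
Why: N-acylation of the oxazolidinone through the mixed pivalic anhydride with LiCl/Et3N activation is the standard mild route to arylacetyl imides and avoids strong base on the acidic arylacetyl unit.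

Step 3
Reactants: 8 4-hydroxybenzaldehyde
Product: 9 4-(triisopropylsilyloxy)benzaldehyde
Conditions: TIPSCl, imidazole, DMF, rt
Reagents that add atoms: chlorotriisopropylsilane, CC(C)[Si](Cl)(C(C)C)C(C)C
Why: Phenol silylation with a chlorosilane and imidazole; the bulky silyl ether is chosen to survive enolate, hydride and bromination conditions and to leave with fluoride without touching benzyl ethers.

Step 4
Reactants: 9 4-(triisopropylsilyloxy)benzaldehyde
Product: 10 [4-(triisopropylsilyloxy)phenyl]methanol
Conditions: NaBH4, MeOH, 0 °C
Reagents that add atoms: none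
Why: Borohydride reduction of an aromatic aldehyde; the aryl silyl ether is unaffected.

Step 5
Reactants: 10 [4-(triisopropylsilyloxy)phenyl]methanol
Product: 11 4-(triisopropylsilyloxy)benzyl bromide
Conditions: CBr4, PPh3, CH2Cl2, 0 °C
Reagents that add atoms: carbon tetrabromide, BrC(Br)(Br)Br
Why: Appel bromination converts the benzylic alcohol to the bromide under neutral conditions, avoiding acid-induced loss of the silyl group; the electron-rich bromide is used without storage.

Step 6
Reactants: 7 (4R)-4-benzyl-3-{[2,4-bis(benzyloxy)phenyl]acetyl}-1,3-oxazolidin-2-one; 11 4-(triisopropylsilyloxy)benzyl bromide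
Product: 13 (4R)-4-benzyl-3-{(2R)-2-[2,4-bis(benzyloxy)phenyl]-3-[4-(triisopropylsilyloxy)phenyl]propanoyl}-1,3-oxazolidin-2-one, via sodium Z-enolate 12 (not isolated)
Conditions: NaN(SiMe3)2, THF, −78 °C; then 11, −78 → −40 °C
Reagents that add atoms: none
Why: Evans asymmetric alkylation: the chelated Z-enolate 12 is shielded on one face by the C4 benzyl group of the (R)-auxiliary, so the benzylic bromide enters from the opposite face and sets the new centre (the future C3) as R. Low temperature and a reactive benzylic electrophile limit proton exchange at the acidic α-aryl position.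

Step 7
Reactants: 13 (4R)-4-benzyl-3-{(2R)-2-[2,4-bis(benzyloxy)phenyl]-3-[4-(triisopropylsilyloxy)phenyl]propanoyl}-1,3-oxazolidin-2-one
Product: 14 (2R)-2-[2,4-bis(benzyloxy)phenyl]-3-[4-(triisopropylsilyloxy)phenyl]propan-1-ol
Conditions: LiBH4, H2O (1 equiv), Et2O/THF, 0 °C
Reagents that add atoms: none
Why: Reductive cleavage of the imide by LiBH4 at the exocyclic carbonyl releases the primary alcohol and the auxiliary without epimerising the α-aryl centre, which from here on is no longer next to a carbonyl group.

Step 8
Reactants: 14 (2R)-2-[2,4-bis(benzyloxy)phenyl]-3-[4-(triisopropylsilyloxy)phenyl]propan-1-ol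
Product: 15 4-{(2R)-2-[2,4-bis(benzyloxy)phenyl]-3-hydroxypropyl}phenol
Conditions: Bu4NF, AcOH, THF, 0 °C
Reagents that add atoms: none
Why: Fluoride cleavage of the aryl silyl ether, buffered with acetic acid; benzyl ethers and the primary alcohol are untouched.

Step 9
Reactants: 15 4-{(2R)-2-[2,4-bis(benzyloxy)phenyl]-3-hydroxypropyl}phenol
Product: 17 4-{(2R)-2-[2,4-bis(benzyloxy)phenyl]-3-hydroxypropyl}-4-hydroxycyclohexa-2,5-dien-1-one, via para-peroxyquinol 16 (not isolated)
Conditions: Oxone (2KHSO5·KHSO4·K2SO4), NaHCO3, MeCN/H2O, rt; then Na2S2O3 (aq), 0 °C
Reagents that add atoms: potassium peroxymonosulfate (KHSO5, the active component of Oxone), [K+].OOS([O-])(=O)=O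
Why: Singlet oxygen released from peroxymonosulfate in bicarbonate adds to the para position of the phenolate to give peroxyquinol 16, which thiosulfate reduces to the quinol; this is the known oxidative dearomatisation of para-alkylphenols. No ipso cation is involved, so the free primary hydroxyl cannot spirocyclise and needs no protection, and the dibenzyl resorcinol ring reacts with singlet oxygen far more slowly than a phenolate.

Step 10
Reactants: 17 4-{(2R)-2-[2,4-bis(benzyloxy)phenyl]-3-hydroxypropyl}-4-hydroxycyclohexa-2,5-dien-1-one
Product: 19 (3R)-3-[2,4-bis(benzyloxy)phenyl]chroman-7-ol, via cis-fused hydroxy enone 18 (not isolated)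
Conditions: DBU (0.2 equiv), CH2Cl2, 0 °C → rt; then TsOH·H2O (0.5 equiv), rt → 40 °C
Reagents that add atoms: none
Why: DBU generates the primary alkoxide, which adds to a β carbon of the cross-conjugated dienone (intramolecular oxa-Michael addition), forming the O1–C8a bond and ring C as the hydroxy enone 18. The closure is 6-exo-trig through a chair-like array, and the short tether makes the ring fusion cis. On acidification the ketone enolises towards C8, the tertiary allylic C4a hydroxyl ionises to a cyclohexadienyl (arenium) cation, and loss of the C8a proton gives aromatic ring A with O1 meta to the C7 hydroxyl. The closest known reactions are the base-mediated cyclisation of 4-(hydroxyalkyl)-4-hydroxycyclohexadienones to cis-fused bicyclic ethers and the acid-promoted dehydrative aromatisation of quinol conjugate adducts to meta-substituted phenols. No new stereocentre survives: C4a and C8a become sp2, so both diastereomeric adducts give the same product, and C3, which is neither α to the carbonyl nor involved in any bond change, keeps its R configuration. The selectivity needed is addition–dehydration in preference to acid-induced alkyl migration of the quinol; adding base first converts the dienone into the ether adduct before any acid is present, and the mild sulfonic acid leaves the benzyl ethers intact.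

Step 11
Reactants: 19 (3R)-3-[2,4-bis(benzyloxy)phenyl]chroman-7-ol
Product: 20 (3R)-3-(2,4-dihydroxyphenyl)chroman-7-ol
Conditions: H2 (1 atm), Pd/C, EtOAc/MeOH, rt
Reagents that add atoms: none
Why: Catalytic hydrogenolysis of the two aryl benzyl ethers; the chroman C–O bonds are not benzylic and the molecule has no other reducible group at this stage.

Step 12
Reactants: 20 (3R)-3-(2,4-dihydroxyphenyl)chroman-7-ol
Product: 21 (3R)-7-(methoxymethoxy)-3-[2,4-bis(methoxymethoxy)phenyl]chroman
Conditions: MOMCl (4 equiv), iPr2NEt, CH2Cl2, 0 → 40 °C
Reagents that add atoms: chloromethyl methyl ether (three equivalents are incorporated), COCCl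
Why: Base-mediated alkylation of the three phenols with chloromethyl methyl ether gives the acetal ethers that direct the metalation in the next step and leave under mild acid.

Step 13
Reactants: 21 (3R)-7-(methoxymethoxy)-3-[2,4-bis(methoxymethoxy)phenyl]chroman; 22 prenyl bromide (1-bromo-3-methylbut-2-ene)
Product: 25 (3R)-7-(methoxymethoxy)-3-[2,4-bis(methoxymethoxy)-3-(3-methylbut-2-enyl)phenyl]-8-(3-methylbut-2-enyl)chroman, via C8,C3'-dilithio species 23 (not isolated), via C8,C3'-dicopper species 24 (not isolated)
Conditions: n-BuLi (excess), TMEDA, THF, −20 → 0 °C; CuBr·SMe2, −40 °C; then 22 (2.5 equiv), −40 °C → rt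
Reagents that add atoms: prenyl bromide (the second equivalent of 22; one prenyl group goes to C8 and one to C3'), CC(C)=CCBr
Why: Directed ortho-metalation: C8 lies between O1 and the C7 acetal ether and C3' between the two ring B acetal ethers, so each is the kinetically most acidic position of its ring and is lithiated in preference to C6, C5' and the benzylic hydrogens. Transmetalation to monovalent copper makes each arylmetal couple with one molecule of prenyl bromide at its primary carbon (SN2 and not SN2'), as known for oxygen-flanked lithiation–prenylation of protected resorcinols.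

Step 14
Reactants: 25 (3R)-7-(methoxymethoxy)-3-[2,4-bis(methoxymethoxy)-3-(3-methylbut-2-enyl)phenyl]-8-(3-methylbut-2-enyl)chroman
Product: 26 Kanzonol X, (3R)-3-[2,4-dihydroxy-3-(3-methylbut-2-enyl)phenyl]-8-(3-methylbut-2-enyl)chroman-7-ol
Conditions: HCl (3 M aq), MeOH, 40 °C
Reagents that add atoms: none
Why: Acid-catalysed acetal exchange with methanol removes the three methoxymethyl groups; dilute acid and moderate temperature are chosen because ortho-prenylphenols cyclise to 2,2-dimethylchromans under more forcing acid.

## Compound list

1 | methyl (2,4-dihydroxyphenyl)acetate | COC(=O)Cc1ccc(O)cc1O | starting material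
2 | benzyl bromide | BrCc1ccccc1 | starting material
3 | methyl [2,4-bis(benzyloxy)phenyl]acetate (formed in the flask) | COC(=O)Cc1ccc(OCc2ccccc2)cc1OCc1ccccc1 | intermediate
4 | [2,4-bis(benzyloxy)phenyl]acetic acid | OC(=O)Cc1ccc(OCc2ccccc2)cc1OCc1ccccc1 | intermediate
5 | (4R)-4-benzyl-1,3-oxazolidin-2-one | O=C1N[C@H](Cc2ccccc2)CO1 | starting material
6 | [2,4-bis(benzyloxy)phenyl]acetic pivalic anhydride (formed in the flask) | CC(C)(C)C(=O)OC(=O)Cc1ccc(OCc2ccccc2)cc1OCc1ccccc1 | intermediate
7 | (4R)-4-benzyl-3-{[2,4-bis(benzyloxy)phenyl]acetyl}-1,3-oxazolidin-2-one | O=C(Cc1ccc(OCc2ccccc2)cc1OCc1ccccc1)N1C(=O)OC[C@H]1Cc1ccccc1 | intermediate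
8 | 4-hydroxybenzaldehyde | O=Cc1ccc(O)cc1 | starting material
9 | 4-(triisopropylsilyloxy)benzaldehyde | O=Cc1ccc(O[Si](C(C)C)(C(C)C)C(C)C)cc1 | intermediate
10 | [4-(triisopropylsilyloxy)phenyl]methanol | OCc1ccc(O[Si](C(C)C)(C(C)C)C(C)C)cc1 | intermediate
11 | 4-(triisopropylsilyloxy)benzyl bromide | BrCc1ccc(O[Si](C(C)C)(C(C)C)C(C)C)cc1 | intermediate
12 | sodium (Z)-enolate of imide 7 (formed in the flask) | [Na+].[O-]/C(=C\c1ccc(OCc2ccccc2)cc1OCc1ccccc1)N1C(=O)OC[C@H]1Cc1ccccc1 | intermediate
13 | (4R)-4-benzyl-3-{(2R)-2-[2,4-bis(benzyloxy)phenyl]-3-[4-(triisopropylsilyloxy)phenyl]propanoyl}-1,3-oxazolidin-2-one | O=C([C@H](Cc1ccc(O[Si](C(C)C)(C(C)C)C(C)C)cc1)c1ccc(OCc2ccccc2)cc1OCc1ccccc1)N1C(=O)OC[C@H]1Cc1ccccc1 | intermediate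
14 | (2R)-2-[2,4-bis(benzyloxy)phenyl]-3-[4-(triisopropylsilyloxy)phenyl]propan-1-ol | OC[C@H](Cc1ccc(O[Si](C(C)C)(C(C)C)C(C)C)cc1)c1ccc(OCc2ccccc2)cc1OCc1ccccc1 | intermediate
15 | 4-{(2R)-2-[2,4-bis(benzyloxy)phenyl]-3-hydroxypropyl}phenol | OC[C@H](Cc1ccc(O)cc1)c1ccc(OCc2ccccc2)cc1OCc1ccccc1 | intermediate
16 | 4-{(2R)-2-[2,4-bis(benzyloxy)phenyl]-3-hydroxypropyl}-4-hydroperoxycyclohexa-2,5-dien-1-one (formed in the flask) | O=C1C=CC(OO)(C[C@@H](CO)c2ccc(OCc3ccccc3)cc2OCc2ccccc2)C=C1 | intermediate
17 | 4-{(2R)-2-[2,4-bis(benzyloxy)phenyl]-3-hydroxypropyl}-4-hydroxycyclohexa-2,5-dien-1-one | O=C1C=CC(O)(C[C@@H](CO)c2ccc(OCc3ccccc3)cc2OCc2ccccc2)C=C1 | intermediate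
18 | (3R,4aR,8aR)-3-[2,4-bis(benzyloxy)phenyl]-4a-hydroxy-2,3,4,4a,8,8a-hexahydro-7H-chromen-7-one, cis-fused (formed in the flask together with its cis-fused (4aS,8aS) diastereomer) | O=C1C[C@H]2OC[C@@H](c3ccc(OCc4ccccc4)cc3OCc3ccccc3)C[C@@]2(O)C=C1 | intermediate
19 | (3R)-3-[2,4-bis(benzyloxy)phenyl]chroman-7-ol | Oc1ccc2c(c1)OC[C@@H](c1ccc(OCc3ccccc3)cc1OCc1ccccc1)C2 | intermediate
20 | (3R)-3-(2,4-dihydroxyphenyl)chroman-7-ol | Oc1ccc2c(c1)OC[C@@H](c1ccc(O)cc1O)C2 | intermediate
21 | (3R)-7-(methoxymethoxy)-3-[2,4-bis(methoxymethoxy)phenyl]chroman | COCOc1ccc2c(c1)OC[C@@H](c1ccc(OCOC)cc1OCOC)C2 | intermediate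
22 | prenyl bromide (1-bromo-3-methylbut-2-ene) | CC(C)=CCBr | starting material
23 | C8,C3'-dilithio derivative of 21 (formed in the flask) | COCOc1ccc2c(c1[Li])OC[C@@H](c1ccc(OCOC)c([Li])c1OCOC)C2 | intermediate
24 | C8,C3'-dicopper derivative of 21 (formed in the flask) | COCOc1ccc2c(c1[Cu])OC[C@@H](c1ccc(OCOC)c([Cu])c1OCOC)C2 | intermediate
25 | (3R)-7-(methoxymethoxy)-3-[2,4-bis(methoxymethoxy)-3-(3-methylbut-2-enyl)phenyl]-8-(3-methylbut-2-enyl)chroman | COCOc1ccc2c(c1CC=C(C)C)OC[C@@H](c1ccc(OCOC)c(CC=C(C)C)c1OCOC)C2 | intermediate
26 | Kanzonol X, (3R)-3-[2,4-dihydroxy-3-(3-methylbut-2-enyl)phenyl]-8-(3-methylbut-2-enyl)chroman-7-ol | CC(C)=CCc1c(O)ccc([C@@H]2COc3c(ccc(O)c3CC=C(C)C)C2)c1O | target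

## Step count and least certain steps

Total: 14 steps. Longest linear sequence: 12 steps (8 → 26, steps 3–14); the branch from 1 runs 11 steps (steps 1, 2, 6–14).

**Step 10 (key step).** After acidification the tertiary C4a hydroxyl may ionise slowly, because the developing cation is conjugated with the enone until the ketone enolises. During that time the ether could reopen by retro-conjugate addition, and the regenerated quinol could undergo acid-induced alkyl migration. Fallback: starting from 17, the DBU stage is worked up on its own and 18 is isolated. Burgess reagent (methyl N-(triethylammoniosulfonyl)carbamate) in THF at 50 °C converts the tertiary alcohol into the sulfamate ester F1. The cis ring fusion places the C8a hydrogen on the same face as this leaving group, so syn elimination gives the dienone tautomer of ring A and thus 19 without Brønsted acid; elimination towards C4 would give a cross-conjugated isomer that the amine present should tautomerise to the same phenol. The route is rejoined at 19.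

**Step 9.** Capture of singlet oxygen by the poorly water-soluble phenolate may be inefficient, so that the oxidant is spent unproductively. The hydroperoxide may also be diverted under base (oxygen transfer to its own dienone) before it is reduced. Partial ring closure of 17 to 18 in the bicarbonate medium would be harmless, since both go on to 19. Fallback, setting out from 14: Ac2O/pyridine/DMAP gives the acetate F2. Bu4NF/AcOH then gives the phenol acetate F3. PhI(OAc)2 (trivalent iodine) in MeCN/H2O at 0 °C gives the para-quinol acetate F4 by water capture of the phenoxenium ion; the ester oxygen is too weak a nucleophile to spirocyclise. K2CO3 in MeOH removes the acetate and closes ring C in the same flask through 17 and 18, and acidification with TsOH gives 19, where the route is rejoined.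

**Step 6.** The α-aryl hydrogen of product 13 is acidic, so proton exchange between 13 and enolate 12 may erode the configuration. Alkylation of the hindered ortho-substituted enolate may also be slow enough for the enolate to fragment. Fallback, setting out from acid 4 and aldehyde 8: Perkin condensation (Ac2O, Et3N, 110 °C, then aqueous NaOH) gives the (E)-2,3-diarylacrylic acid F5. Enantioselective hydrogenation with Ru(OAc)2(BINAP) (divalent ruthenium, the BINAP enantiomer chosen to deliver the R acid; benzyl ethers survive homogeneous hydrogenation) gives the propanoic acid F6. Reduction with BH3·THF gives 15, where the route is rejoined.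

**Step 13.** The second metalation may lag behind the first, leaving mono-prenylated material. The allylic bromide may be attacked at its tertiary terminus or consumed by coupling with excess organometallic, giving mixtures that are hard to separate. Deprotonation at the benzylic C3 hydrogen would endanger the configuration, though the oxygen-flanked ring positions are far more acidic kinetically. Fallback, setting out from 21: the same dimetalation and copper transmetalation is quenched with allyl bromide, which has no regiochemical ambiguity, to give the 8,3'-diallyl compound F7. Twofold cross-metathesis with 2-methylbut-2-ene and the second-generation Grubbs catalyst RuCl2(=CHPh)(PCy3)(H2IMes) converts both allyl groups into prenyl groups and rejoins the route at 25.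

**Step 14.** Acid strong enough to remove three aryl acetal ethers may also protonate the prenyl olefins, leading to cyclisation onto the neighbouring phenols (2,2-dimethylchroman formation) or to hydration. Fallback, setting out from 20: SEMCl/iPr2NEt gives the tris[2-(trimethylsilyl)ethoxymethyl] ether F8, which directs metalation as well as the methoxymethyl ether does. The lithiation–copper–prenyl bromide sequence of step 13 gives the bis-prenyl compound F9. Bu4NF in DMPU at 60 °C removes the three groups without acid and gives 26 directly.

## Further compounds

F1 | step 10 | methyl N-({(3R,4aR,8aR)-3-[2,4-bis(benzyloxy)phenyl]-7-oxo-2,3,4,7,8,8a-hexahydro-4aH-chromen-4a-yl}oxysulfonyl)carbamate (sulfamate ester of 18) | O=C1C[C@H]2OC[C@@H](c3ccc(OCc4ccccc4)cc3OCc3ccccc3)C[C@@]2(OS(=O)(=O)NC(=O)OC)C=C1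
F2 | step 9 | (2R)-2-[2,4-bis(benzyloxy)phenyl]-3-[4-(triisopropylsilyloxy)phenyl]propyl acetate | CC(=O)OC[C@H](Cc1ccc(O[Si](C(C)C)(C(C)C)C(C)C)cc1)c1ccc(OCc2ccccc2)cc1OCc1ccccc1
F3 | step 9 | (2R)-2-[2,4-bis(benzyloxy)phenyl]-3-(4-hydroxyphenyl)propyl acetate | CC(=O)OC[C@H](Cc1ccc(O)cc1)c1ccc(OCc2ccccc2)cc1OCc1ccccc1
F4 | step 9 | (2R)-2-[2,4-bis(benzyloxy)phenyl]-3-(1-hydroxy-4-oxocyclohexa-2,5-dien-1-yl)propyl acetate | CC(=O)OC[C@H](CC1(O)C=CC(=O)C=C1)c1ccc(OCc2ccccc2)cc1OCc1ccccc1
F5 | step 6 | (2E)-2-[2,4-bis(benzyloxy)phenyl]-3-(4-hydroxyphenyl)prop-2-enoic acid | OC(=O)/C(=C/c1ccc(O)cc1)c1ccc(OCc2ccccc2)cc1OCc1ccccc1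
F6 | step 6 | (2R)-2-[2,4-bis(benzyloxy)phenyl]-3-(4-hydroxyphenyl)propanoic acid | OC(=O)[C@H](Cc1ccc(O)cc1)c1ccc(OCc2ccccc2)cc1OCc1ccccc1
F7 | step 13 | (3R)-8-allyl-3-[3-allyl-2,4-bis(methoxymethoxy)phenyl]-7-(methoxymethoxy)chroman | COCOc1ccc2c(c1CC=C)OC[C@@H](c1ccc(OCOC)c(CC=C)c1OCOC)C2
F8 | step 14 | (3R)-7-{[2-(trimethylsilyl)ethoxy]methoxy}-3-(2,4-bis{[2-(trimethylsilyl)ethoxy]methoxy}phenyl)chroman | C[Si](C)(C)CCOCOc1ccc2c(c1)OC[C@@H](c1ccc(OCOCC[Si](C)(C)C)cc1OCOCC[Si](C)(C)C)C2
F9 | step 14 | (3R)-8-(3-methylbut-2-enyl)-7-{[2-(trimethylsilyl)ethoxy]methoxy}-3-[3-(3-methylbut-2-enyl)-2,4-bis{[2-(trimethylsilyl)ethoxy]methoxy}phenyl]chroman | C[Si](C)(C)CCOCOc1ccc2c(c1CC=C(C)C)OC[C@@H](c1ccc(OCOCC[Si](C)(C)C)c(CC=C(C)C)c1OCOCC[Si](C)(C)C)C2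
A1 | alternative 1 | (3R)-3-[2,4-bis(methoxymethoxy)-3-(3-methylbut-2-enyl)phenyl]-7-(methoxymethoxy)-8-(3-methylbut-2-enyl)chroman-2-one | CC(C)=CCc1c(OCOC)ccc([C@@H]2C(=O)Oc3c(ccc(OCOC)c3CC=C(C)C)C2)c1OCOC
A2 | alternative 1 | 3-(methoxymethoxy)-6-methylidene-2-(3-methylbut-2-enyl)cyclohexa-2,4-dien-1-one (ring A ortho-quinone methide) | C=C1C=CC(OCOC)=C(CC=C(C)C)C1=O
A3 | alternative 1 | [2,4-bis(methoxymethoxy)-3-(3-methylbut-2-enyl)phenyl]acetic acid | OC(=O)Cc1ccc(OCOC)c(CC=C(C)C)c1OCOC
A4 | alternative 1 | (2R)-2-[2,4-bis(methoxymethoxy)-3-(3-methylbut-2-enyl)phenyl]-3-[2-hydroxy-4-(methoxymethoxy)-3-(3-methylbut-2-enyl)phenyl]propan-1-ol | OC[C@H](Cc1ccc(OCOC)c(CC=C(C)C)c1O)c1ccc(OCOC)c(CC=C(C)C)c1OCOC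
A5 | alternative 2 | 7,4'-bis(triisopropylsilyl) ether of Kanzonol X | CC(C)=CCc1c(O[Si](C(C)C)(C(C)C)C(C)C)ccc([C@@H]2COc3c(ccc(O[Si](C(C)C)(C(C)C)C(C)C)c3CC=C(C)C)C2)c1O
A6 | alternative 2 | (3E)-1-diazo-4-[(3R)-8-(3-methylbut-2-enyl)-7-(triisopropylsilyloxy)chroman-3-yl]but-3-en-2-one | [N-]=[N+]=CC(=O)/C=C/[C@@H]1COc2c(CC=C(C)C)c(O[Si](C(C)C)(C(C)C)C(C)C)ccc2C1
A7 | alternative 2 | triisopropyl[(5-methylhex-4-en-1-yn-1-yl)oxy]silane | CC(C)=CCC#CO[Si](C(C)C)(C(C)C)C(C)C
A8 | alternative 3 | tris(methoxymethyl) ether of Kanzonol X (identical with 25) | CC(C)=CCc1c(OCOC)ccc([C@@H]2COc3c(ccc(OCOC)c3CC=C(C)C)C2)c1OCOC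
A9 | alternative 3 | (3R)-7-(methoxymethoxy)-3-[2,4-bis(methoxymethoxy)phenyl]chroman (identical with 21) | COCOc1ccc2c(c1)OC[C@@H](c1ccc(OCOC)cc1OCOC)C2
A10 | alternative 3 | 7-(methoxymethoxy)-3-[2,4-bis(methoxymethoxy)phenyl]-2H-chromene | COCOc1ccc2C=C(c3ccc(OCOC)cc3OCOC)COc2c1
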